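The 2,2-dimethyl-2H-pyran ring is made by base-induced ring contraction of a 3-methyl-2,5-dihydro-1-benzoxepine (step 6); the route is 15 steps, with a longest linear sequence of 11.

**Strategy.** Ring C of the isoflavan is cut at C3–C4 and O1–C2: an Evans benzylation joins a ring B arylacetyl imide to a ring A benzyl bromide, and reduction plus Mitsunobu etherification close ring C. The 2,2-dimethyl-2H-pyran ring fused to ring B is reached by ring contraction. A 3-methyl-2,5-dihydro-1-benzoxepine, made by ring-closing metathesis, is opened by base through 1,4-elimination of its own aryloxide; the (Z)-dienylphenol then closes by 1,7-hydrogen shift and oxa-6π electrocyclisation. In one operation the oxepine becomes the pyran: the step exploits the cis C3=C4 alkene and the O1–C2(CH3)2 unit of the pyran ring, the OCH2 ring carbon of the oxepine ending as one C2 methyl group.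

Key step: step 6

Remark: the stereocentre of the target is read as (3R). Compounds 1, 12 and 15 and prenylboronic acid pinacol ester are taken as purchased; 1 is the lactone of commercial 2,4-dihydroxyphenylacetic acid.

**Ring B fragment**

Step 1
Reactants: 1 6-hydroxybenzofuran-2(3H)-one
Product: 2 6-(methoxymethoxy)benzofuran-2(3H)-one
Conditions: MOMCl, i-Pr2NEt, CH2Cl2, 0 °C
Reagents that add atoms: chloromethyl methyl ether, COCCl
Why: O-alkylation of the only free phenol (acetal protection); the lactone keeps the second ring B oxygen masked, so the two oxygens are told apart without a selectivity problem.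

Step 2
Reactants: 2 6-(methoxymethoxy)benzofuran-2(3H)-one
Product: 4 methyl 2-[2-(allyloxy)-4-(methoxymethoxy)phenyl]acetate, via ring-opened phenoxide ester 3 (not isolated)
Conditions: NaOMe (1.1 equiv), MeOH, 0 °C; then allyl bromide, DMF, 25 °C
Reagents that add atoms: sodium methoxide, C[O-].[Na+]; allyl bromide, C=CCBr
Why: methoxide opens the aryl lactone by transesterification and frees only the 2'-phenoxide, which is allylated in the same flask (Williamson ether synthesis).

Step 3
Reactants: 4 methyl 2-[2-(allyloxy)-4-(methoxymethoxy)phenyl]acetate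
Product: 5 methyl 2-[3-allyl-2-hydroxy-4-(methoxymethoxy)phenyl]acetate
Conditions: 1,2-dichlorobenzene, 180 °C; then K2CO3 (cat.), MeOH, 25 °C
Reagents that add atoms: none
Why: aromatic Claisen rearrangement ([3,3] shift, then tautomerisation) should deliver the allyl group to C3', the only unsubstituted ortho carbon; the brief methanolic carbonate treatment ensures the product is isolated as the open hydroxy ester.

Step 4
Reactants: 5 methyl 2-[3-allyl-2-hydroxy-4-(methoxymethoxy)phenyl]acetate
Product: 6 methyl 2-{3-allyl-4-(methoxymethoxy)-2-[(2-methylprop-2-en-1-yl)oxy]phenyl}acetate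
Conditions: methallyl chloride, K2CO3, NaI (cat.), DMF, 60 °C
Reagents that add atoms: 3-chloro-2-methylprop-1-ene, CC(=C)CCl
Why: Williamson etherification of the phenol with an allylic halide (iodide catalysis); carbonate is too weak to enolise the arylacetate.

Step 5
Reactants: 6 methyl 2-{3-allyl-4-(methoxymethoxy)-2-[(2-methylprop-2-en-1-yl)oxy]phenyl}acetate
Product: 7 methyl 2-[6-(methoxymethoxy)-3-methyl-2,5-dihydro-1-benzoxepin-9-yl]acetate
Conditions: second-generation Grubbs catalyst (3 mol%), CH2Cl2, 40 °C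
Reagents that add atoms: none
Why: ring-closing metathesis of the C-allyl and O-methallyl groups closes the seven-membered ring with a trisubstituted, necessarily cis ring alkene and loss of ethylene.

Step 6
Reactants: 7 methyl 2-[6-(methoxymethoxy)-3-methyl-2,5-dihydro-1-benzoxepin-9-yl]acetate
Product: 11 2-[5-(methoxymethoxy)-2,2-dimethyl-2H-chromen-8-yl]acetic acid, via oxepine carboxylate 8 (not isolated), via Z-dienylphenol carboxylate 9 (not isolated), via o-quinone methide 10 (not isolated)
Conditions: KOt-Bu (4 equiv), H2O (1.2 equiv), DMSO, 25 → 55 °C; then pH 7 phosphate buffer, 65 °C; then dil. HCl, 0 °C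
Reagents that add atoms: water, O
Why: Hydroxide made from KOt-Bu and water cleaves the methyl ester (8); KOt-Bu/DMSO then removes a benzylic–allylic C5 proton of the oxepine, and the allyl anion expels the ring aryloxide from C2 (vinylogous E1cB, 1,4-elimination), opening the seven-membered ring to dienylphenoxide 9. At pH 7 the phenol should undergo a thermal 1,7-hydrogen shift to o-quinone methide 10, whose 1-oxatriene closes the six-membered pyran by a disrotatory oxa-6π electrocyclisation that restores the arene. The closest known reaction types are the base-induced 1,4-elimination of allylic ethers to 1,3-dienes and the thermal return of ring-opened (photochromic) 2H-chromenes, in which (Z)-o-dienylphenols close to chromenes. No stereocentre is formed; the cis geometry of the future C3=C4 bond is fixed because the styrenyl double bond forms while the ring still holds its two substituents cis. The step needs deprotonation at C5 rather than at the OCH2 group, and the ring B oxygen next to C5a must not be a phenoxide: the doubly activated C5–H and the MOM ether secure both, and the carboxylate form keeps the freed 2'-phenol from lactonising.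

Step 7
Reactants: 11 2-[5-(methoxymethoxy)-2,2-dimethyl-2H-chromen-8-yl]acetic acid; 12 (4R)-4-benzyl-1,3-oxazolidin-2-one
Product: 14 (4R)-4-benzyl-3-{[5-(methoxymethoxy)-2,2-dimethyl-2H-chromen-8-yl]acetyl}-1,3-oxazolidin-2-one, via mixed pivalic anhydride 13 (not isolated)
Conditions: PivCl, Et3N, THF, −20 °C; then 12, LiCl, 25 °C
Reagents that add atoms: pivaloyl chloride, CC(C)(C)C(Cl)=O (its atoms stay only in 13)
Why: N-acylation of the oxazolidinone through the mixed anhydride, attacked at the less hindered arylacetyl carbonyl (LiCl/amine acylation protocol).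

**Ring A fragment**

Step 8
Reactants: 15 5-bromo-2,4-dihydroxybenzaldehyde
Product: 16 5-bromo-2,4-bis(methoxymethoxy)benzaldehyde
Conditions: MOMCl (3 equiv), i-Pr2NEt, DMF, 0 → 25 °C
Reagents that add atoms: chloromethyl methyl ether, COCCl
Why: double acetal protection of both phenols; excess reagent in DMF also caps the hydrogen-bonded 2-OH.

Step 9
Reactants: 16 5-bromo-2,4-bis(methoxymethoxy)benzaldehyde
Product: 17 2,4-bis(methoxymethoxy)-5-(3-methylbut-2-en-1-yl)benzaldehyde
Conditions: prenylB(pin), PdCl2(dppf) (5 mol%), K2CO3, 1,4-dioxane/H2O, 80 °C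
Reagents that add atoms: 4,4,5,5-tetramethyl-2-(3-methylbut-2-en-1-yl)-1,3,2-dioxaborolane, CC(C)=CCB1OC(C)(C)C(C)(C)O1
Why: Suzuki–Miyaura coupling of the aryl bromide with the allylboronate; reductive elimination at the unhindered CH2 terminus should give the linear prenyl arene, and the aldehyde and MOM ethers tolerate the conditions.

Step 10
Reactants: 17 2,4-bis(methoxymethoxy)-5-(3-methylbut-2-en-1-yl)benzaldehyde
Product: 18 [2,4-bis(methoxymethoxy)-5-(3-methylbut-2-en-1-yl)phenyl]methanol
Conditions: NaBH4, MeOH, 0 °C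
Reagents that add atoms: none
Why: chemoselective hydride reduction of the aldehyde; the isolated trisubstituted alkene is inert.

Step 11
Reactants: 18 [2,4-bis(methoxymethoxy)-5-(3-methylbut-2-en-1-yl)phenyl]methanol
Product: 19 1-(bromomethyl)-2,4-bis(methoxymethoxy)-5-(3-methylbut-2-en-1-yl)benzene
Conditions: CBr4, PPh3, CH2Cl2, 0 °C; used at once
Reagents that add atoms: carbon tetrabromide, BrC(Br)(Br)Br
Why: Appel bromination under non-acidic conditions, which spare the MOM ethers and the prenyl group; the electron-rich benzyl bromide is carried on without storage.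

**Union and ring C**

Step 12
Reactants: 14 (4R)-4-benzyl-3-{[5-(methoxymethoxy)-2,2-dimethyl-2H-chromen-8-yl]acetyl}-1,3-oxazolidin-2-one; 19 1-(bromomethyl)-2,4-bis(methoxymethoxy)-5-(3-methylbut-2-en-1-yl)benzene
Product: 20 (4R)-4-benzyl-3-{(2R)-3-[2,4-bis(methoxymethoxy)-5-(3-methylbut-2-en-1-yl)phenyl]-2-[5-(methoxymethoxy)-2,2-dimethyl-2H-chromen-8-yl]propanoyl}-1,3-oxazolidin-2-one
Conditions: NaN(SiMe3)2 (1.05 equiv), THF, −78 °C; then 19, −78 → −30 °C
Reagents that add atoms: none
Why: Evans asymmetric alkylation; the chelated (Z)-sodium enolate is shielded on one face by the 4-benzyl group, so the benzyl bromide adds to the other face, which with the (R)-auxiliary should set the (2R) centre that becomes C3.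

Step 13
Reactants: 20 the alkylated imide
Product: 21 (2R)-3-[2,4-bis(methoxymethoxy)-5-(3-methylbut-2-en-1-yl)phenyl]-2-[5-(methoxymethoxy)-2,2-dimethyl-2H-chromen-8-yl]propan-1-ol
Conditions: LiBH4, H2O (1 equiv), Et2O, 0 °C
Reagents that add atoms: none
Why: reductive cleavage of the N-acyl oxazolidinone at the exocyclic carbonyl gives the primary alcohol and the recovered auxiliary; the cold, weakly basic conditions should leave the benzylic stereocentre untouched.

Step 14
Reactants: 21 the tris-MOM alcohol
Product: 22 4-[(2R)-3-hydroxy-2-(5-hydroxy-2,2-dimethyl-2H-chromen-8-yl)propyl]-6-(3-methylbut-2-en-1-yl)benzene-1,3-diol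
Conditions: HCl (0.5 M in MeOH), 25 °C
Reagents that add atoms: none
Why: acid-catalysed transacetalisation to methanol removes the three aryl MOM groups; acetal cleavage should be much faster than protonation of the prenyl or chromene alkene under dilute methanolic acid.

Step 15
Reactants: 22 the phenolic triol-alcohol
Product: 23 (3R)-3-(5-hydroxy-2,2-dimethyl-2H-chromen-8-yl)-6-(3-methylbut-2-en-1-yl)chroman-7-ol (target)
Conditions: PPh3, DIAD, THF (0.01 M), 0 → 25 °C
Reagents that add atoms: none
Why: intramolecular Mitsunobu etherification; only the phenol ortho to the side chain can reach the activated CH2OH carbon (6-exo-tet), and the stereocentre is not a reacting centre, so C3 stays (R).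

**Compound list**

1 | 6-hydroxybenzofuran-2(3H)-one | O=C1Cc2ccc(O)cc2O1 | starting material
2 | 6-(methoxymethoxy)benzofuran-2(3H)-one | O=C1Cc2ccc(OCOC)cc2O1 | intermediate
3 | methyl 2-[2-hydroxy-4-(methoxymethoxy)phenyl]acetate (formed as sodium phenoxide) | COC(=O)Cc1ccc(OCOC)cc1O | intermediate
4 | methyl 2-[2-(allyloxy)-4-(methoxymethoxy)phenyl]acetate | COC(=O)Cc1ccc(OCOC)cc1OCC=C | intermediate
5 | methyl 2-[3-allyl-2-hydroxy-4-(methoxymethoxy)phenyl]acetate | COC(=O)Cc1ccc(OCOC)c(CC=C)c1O | intermediate
6 | methyl 2-{3-allyl-4-(methoxymethoxy)-2-[(2-methylprop-2-en-1-yl)oxy]phenyl}acetate | COC(=O)Cc1ccc(OCOC)c(CC=C)c1OCC(C)=C | intermediate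
7 | methyl 2-[6-(methoxymethoxy)-3-methyl-2,5-dihydro-1-benzoxepin-9-yl]acetate | COC(=O)Cc1ccc(OCOC)c2c1OCC(C)=CC2 | intermediate
8 | 2-[6-(methoxymethoxy)-3-methyl-2,5-dihydro-1-benzoxepin-9-yl]acetic acid (formed as potassium salt) | OC(=O)Cc1ccc(OCOC)c2c1OCC(C)=CC2 | intermediate
9 | 2-{2-hydroxy-4-(methoxymethoxy)-3-[(1Z)-3-methylbuta-1,3-dien-1-yl]phenyl}acetic acid (formed as potassium salt) | OC(=O)Cc1ccc(OCOC)c(/C=C\C(C)=C)c1O | intermediate
10 | 2-[(5Z)-4-(methoxymethoxy)-5-(3-methylbut-2-en-1-ylidene)-6-oxocyclohexa-1,3-dien-1-yl]acetic acid (formed as carboxylate) | OC(=O)CC1=CC=C(OCOC)/C(=C/C=C(C)C)C1=O | intermediate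
11 | 2-[5-(methoxymethoxy)-2,2-dimethyl-2H-chromen-8-yl]acetic acid | OC(=O)Cc1ccc(OCOC)c2c1OC(C)(C)C=C2 | intermediate
12 | (4R)-4-benzyl-1,3-oxazolidin-2-one | O=C1N[C@H](Cc2ccccc2)CO1 | starting material
13 | [5-(methoxymethoxy)-2,2-dimethyl-2H-chromen-8-yl]acetic pivalic anhydride | CC(C)(C)C(=O)OC(=O)Cc1ccc(OCOC)c2c1OC(C)(C)C=C2 | intermediate
14 | (4R)-4-benzyl-3-{[5-(methoxymethoxy)-2,2-dimethyl-2H-chromen-8-yl]acetyl}-1,3-oxazolidin-2-one | O=C(Cc1ccc(OCOC)c2c1OC(C)(C)C=C2)N1C(=O)OC[C@H]1Cc1ccccc1 | intermediate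
15 | 5-bromo-2,4-dihydroxybenzaldehyde | O=Cc1cc(Br)c(O)cc1O | starting material
16 | 5-bromo-2,4-bis(methoxymethoxy)benzaldehyde | O=Cc1cc(Br)c(OCOC)cc1OCOC | intermediate
17 | 2,4-bis(methoxymethoxy)-5-(3-methylbut-2-en-1-yl)benzaldehyde | O=Cc1cc(CC=C(C)C)c(OCOC)cc1OCOC | intermediate
18 | [2,4-bis(methoxymethoxy)-5-(3-methylbut-2-en-1-yl)phenyl]methanol | OCc1cc(CC=C(C)C)c(OCOC)cc1OCOC | intermediate
19 | 1-(bromomethyl)-2,4-bis(methoxymethoxy)-5-(3-methylbut-2-en-1-yl)benzene | BrCc1cc(CC=C(C)C)c(OCOC)cc1OCOC | intermediate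
20 | (4R)-4-benzyl-3-{(2R)-3-[2,4-bis(methoxymethoxy)-5-(3-methylbut-2-en-1-yl)phenyl]-2-[5-(methoxymethoxy)-2,2-dimethyl-2H-chromen-8-yl]propanoyl}-1,3-oxazolidin-2-one | O=C(N1C(=O)OC[C@H]1Cc1ccccc1)[C@H](Cc1cc(CC=C(C)C)c(OCOC)cc1OCOC)c1ccc(OCOC)c2c1OC(C)(C)C=C2 | intermediate
21 | (2R)-3-[2,4-bis(methoxymethoxy)-5-(3-methylbut-2-en-1-yl)phenyl]-2-[5-(methoxymethoxy)-2,2-dimethyl-2H-chromen-8-yl]propan-1-ol | OC[C@@H](c1ccc(OCOC)c2c1OC(C)(C)C=C2)Cc1cc(CC=C(C)C)c(OCOC)cc1OCOC | intermediate
22 | 4-[(2R)-3-hydroxy-2-(5-hydroxy-2,2-dimethyl-2H-chromen-8-yl)propyl]-6-(3-methylbut-2-en-1-yl)benzene-1,3-diol | OC[C@@H](c1ccc(O)c2c1OC(C)(C)C=C2)Cc1cc(CC=C(C)C)c(O)cc1O | intermediate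
23 | (3R)-3-(5-hydroxy-2,2-dimethyl-2H-chromen-8-yl)-6-(3-methylbut-2-en-1-yl)chroman-7-ol | CC(C)=CCc1cc2c(cc1O)OC[C@@H](c1ccc(O)c3c1OC(C)(C)C=C3)C2 | target

**Totals**

Total step count: 15. Longest linear sequence: 11 steps (steps 1–7, then 12–15).

**Steps most likely to fail**

1. Step 6. The allyl anion may be reprotonated instead of expelling the aryloxide, so the alkene only migrates into conjugation and the ring stays seven-membered; or the 1,7-hydrogen shift may be slow and leave ring-opened phenol. Fallback: the fallback sets out from 7 and opens the ring under neutral conditions. Pd(PPh3)4 (zerovalent palladium), Et3N, 1,4-dioxane, 90 °C ionises the allylic aryl ether, and β-hydride elimination from the benzylic CH2 (Tsuji–Trost-type 1,4-elimination to a diene) should give methyl 2-{2-hydroxy-4-(methoxymethoxy)-3-[(1E)-3-methylbuta-1,3-dien-1-yl]phenyl}acetate F1. PPTS (cat.), toluene, 80 °C then closes it through the allyl cation, with capture at the tertiary carbon, to methyl 2-[5-(methoxymethoxy)-2,2-dimethyl-2H-chromen-8-yl]acetate F2. LiOH, THF/H2O, 25 °C returns to the route at 11.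

2. Step 14. During acetal cleavage the acid may add the free 7-phenol across the neighbouring prenyl alkene (closing a dimethylchroman) or add methanol across the chromene alkene. Fallback: the fallback sets out from 21 and avoids protic acid. TMSOTf, 2,2'-bipyridyl, MeCN, 0 °C exchanges the aryl MOM groups for silyl groups through pyridinium intermediates and silylates the alcohol, which should give {[(2R)-3-[2,4-bis(trimethylsilyloxy)-5-(3-methylbut-2-en-1-yl)phenyl]-2-[2,2-dimethyl-5-(trimethylsilyloxy)-2H-chromen-8-yl]propyl]oxy}trimethylsilane F4. Water at 25 °C hydrolyses the silyl ethers and returns to the route at 22.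

3. Step 9. Allyl transfer may occur with transposition and give the branched 1,1-dimethylallyl isomer, and the allylboronate may be lost to protodeboronation. Fallback: the fallback sets out from 16 and builds the prenyl group in two steps. Stille coupling (allylSnBu3, Pd(PPh3)4, toluene, 100 °C) should give 5-allyl-2,4-bis(methoxymethoxy)benzaldehyde F3. Cross-metathesis with 2-methylbut-2-ene (second-generation Grubbs catalyst, CH2Cl2, 40 °C) then returns to the route at 17.

Further compounds
F1 | step 6 | methyl 2-{2-hydroxy-4-(methoxymethoxy)-3-[(1E)-3-methylbuta-1,3-dien-1-yl]phenyl}acetate | COC(=O)Cc1ccc(OCOC)c(/C=C/C(C)=C)c1O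
F2 | step 6 | methyl 2-[5-(methoxymethoxy)-2,2-dimethyl-2H-chromen-8-yl]acetate | COC(=O)Cc1ccc(OCOC)c2c1OC(C)(C)C=C2
F3 | step 9 | 5-allyl-2,4-bis(methoxymethoxy)benzaldehyde | O=Cc1cc(CC=C)c(OCOC)cc1OCOC
F4 | step 14 | {[(2R)-3-[2,4-bis(trimethylsilyloxy)-5-(3-methylbut-2-en-1-yl)phenyl]-2-[2,2-dimethyl-5-(trimethylsilyloxy)-2H-chromen-8-yl]propyl]oxy}trimethylsilane | C[Si](C)(C)OC[C@@H](c1ccc(O[Si](C)(C)C)c2c1OC(C)(C)C=C2)Cc1cc(CC=C(C)C)c(O[Si](C)(C)C)cc1O[Si](C)(C)C
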